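Lukianol B is traced back to a 3,4-diarylpyrrole-2-carboxylate whose pyrrole ring is made in one palladium-catalysed operation. With the core numbered C1(=O)–O2–C3=C4–N5–C6=C7–C8=C8a and the aryl groups called ring A (C3), ring B (iodinated, C7) and ring C (C8), the feature exploited is the C6=C7 unit next to N5: C6 and C7 begin as an alkyne on C8 of a dehydrotyrosine, so that arylative cyclisation forms N5–C6 and C7–ring B together. The precursor is a Z-enyne trifluoroacetamide with a silyl-capped alkyne cis to nitrogen; ring B arrives as an isopropyl ether, so that it alone can later be unmasked and iodinated.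

Key step: step 6

Remark: the stereocentre of 1 is erased in step 2 and the target is achiral, so only alkene geometry needs control; step 3 is assumed to place bromine cis to nitrogen, as is usual for amine-mediated β-bromination of dehydroamino esters.

Step 1
Reactants: 1 O-methyl-L-tyrosine methyl ester hydrochloride
Product: 2 methyl (S)-3-(4-methoxyphenyl)-2-(2,2,2-trifluoroacetamido)propanoate
Conditions: (CF3CO)2O, Et3N, CH2Cl2, 0 °C → rt
Reagents that add atoms: trifluoroacetic anhydride, O=C(OC(=O)C(F)(F)F)C(F)(F)F
Why: Acylation of the free-based amine by the anhydride (amide formation) is fast and selective, and any erosion of configuration is irrelevant because the stereocentre is removed in step 2.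

Step 2
Reactants: 2 methyl (S)-3-(4-methoxyphenyl)-2-(2,2,2-trifluoroacetamido)propanoate
Product: 5 methyl (Z)-3-(4-methoxyphenyl)-2-(2,2,2-trifluoroacetamido)acrylate, via N-chloro amide 3 (not isolated), via N-acylimine 4 (not isolated)
Conditions: t-BuOCl, t-BuOK (cat.), THF, 0 °C, dark; then DBU, 0 °C → rt
Reagents that add atoms: tert-butyl hypochlorite, CC(C)(C)OCl (its chlorine is held by 3 only)
Why: N-Chlorination of the amidate followed by base-induced 1,2-dehydrochlorination (the N-chloroamide route to dehydroamino esters) gives acylimine 4, which tautomerises into conjugation with the anisyl ring to the more stable Z-enamide (aryl cis to nitrogen), so the stereocentre of 2 is erased on purpose.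

Step 3
Reactants: 5 methyl (Z)-3-(4-methoxyphenyl)-2-(2,2,2-trifluoroacetamido)acrylate
Product: 7 methyl (Z)-3-bromo-3-(4-methoxyphenyl)-2-(2,2,2-trifluoroacetamido)acrylate, via bromo imine 6 (not isolated)
Conditions: NBS, CH2Cl2, 0 °C → rt; then Et3N, 0 °C → rt
Reagents that add atoms: N-bromosuccinimide, O=C1CCC(=O)N1Br
Why: Electrophilic bromination of the enamide at its β-carbon gives bromo imine 6, and amine-mediated imine–enamine tautomerisation should return the tetrasubstituted enamide mainly as the Z isomer with bromine cis to nitrogen, the usual outcome of this β-bromination of dehydroamino esters, with any E isomer removable by chromatography.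

Step 4
Reactants: 7 methyl (Z)-3-bromo-3-(4-methoxyphenyl)-2-(2,2,2-trifluoroacetamido)acrylate; 8 trimethylsilylacetylene
Product: 9 methyl (Z)-3-(4-methoxyphenyl)-2-(2,2,2-trifluoroacetamido)-5-(trimethylsilyl)pent-2-en-4-ynoate
Conditions: PdCl2(PPh3)2 (cat.), CuI (cat.), Et3N, MeCN, rt
Reagents that add atoms: none
Why: Sonogashira coupling of the vinyl bromide proceeds with retention of alkene geometry, so the alkyne is installed cis to nitrogen, while the silyl cap prevents a second coupling and room temperature avoids premature cyclisation.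

Step 5
Reactants: 10 4-iodophenol
Product: 11 1-iodo-4-isopropoxybenzene
Conditions: 2-bromopropane, K2CO3, DMF, 60 °C
Reagents that add atoms: 2-bromopropane, CC(C)Br
Why: Williamson ether synthesis of the phenoxide with a secondary bromide in a dipolar aprotic solvent, to which the aryl iodide is inert.

Step 6
Reactants: 9 methyl (Z)-3-(4-methoxyphenyl)-2-(2,2,2-trifluoroacetamido)-5-(trimethylsilyl)pent-2-en-4-ynoate; 11 1-iodo-4-isopropoxybenzene
Product: 13 methyl 4-(4-isopropoxyphenyl)-3-(4-methoxyphenyl)-5-(trimethylsilyl)-1H-pyrrole-2-carboxylate, via N-trifluoroacetylpyrrole 12 (not isolated)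
Conditions: Pd(PPh3)4 (5 mol %), Cs2CO3, MeCN, 70 °C; aq. NH4Cl work-up
Reagents that add atoms: none
Why: Oxidative addition of 11 to zerovalent palladium gives an arylpalladium iodide (divalent palladium) that coordinates the silyl alkyne of 9; the carbonate-generated trifluoroacetamide anion attacks C6 on the face opposite the metal, and reductive elimination from the resulting C7 vinyl(aryl)palladium species forms C7–ring B and returns zerovalent palladium, after which the labile N-trifluoroacetyl group of 12 is cleaved by carbonate and water. The closest known reaction is the aminopalladation–reductive elimination of o-alkynyl trifluoroacetanilides with aryl iodides to 3-arylindoles, with the arene double bond replaced here by the C8=C8a enamide bond. The pyrrole closes in a 5-endo-dig mode, which the metal-activated alkyne permits and which is electronically matched because C6 is the δ-carbon of the doubly unsaturated C1 ester. No stereocentre is created. The step needs aryl transfer to C7 and not arylation of the alkyne terminus or plain hydroamination: the trimethylsilyl cap removes the terminal C–H, the Z geometry holds N5 within reach of C6, the acidic trifluoroacetamide supplies the nucleophile under mild base, and an excess of 11 in dry acetonitrile keeps reductive elimination ahead of protonolysis, so ring B can end up only on C7 while ring C is already fixed on C8.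

Step 7
Reactants: 13 methyl 4-(4-isopropoxyphenyl)-3-(4-methoxyphenyl)-5-(trimethylsilyl)-1H-pyrrole-2-carboxylate
Product: 14 methyl 4-(4-isopropoxyphenyl)-3-(4-methoxyphenyl)-1H-pyrrole-2-carboxylate
Conditions: TBAF (1 M in THF, wet), THF, rt → 50 °C
Reagents that add atoms: none
Why: Fluoride-induced protodesilylation: the C–Si bond at the pyrrole α-carbon, activated by the conjugated ester, is cleaved by fluoride and the carbanion protonated by water, while the ester and aryl ethers are untouched.

Step 8
Reactants: 14 methyl 4-(4-isopropoxyphenyl)-3-(4-methoxyphenyl)-1H-pyrrole-2-carboxylate; 15 2-bromo-4'-methoxyacetophenone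
Product: 16 methyl 4-(4-isopropoxyphenyl)-3-(4-methoxyphenyl)-1-[2-(4-methoxyphenyl)-2-oxoethyl]-1H-pyrrole-2-carboxylate
Conditions: K2CO3, DMF, rt
Reagents that add atoms: none
Why: N-Alkylation of the pyrrolide (N–H acidified by the 2-ester) by bimolecular substitution on a reactive α-bromo ketone, now unhindered because the silyl group at C6 is gone.

Step 9
Reactants: 16 methyl 4-(4-isopropoxyphenyl)-3-(4-methoxyphenyl)-1-[2-(4-methoxyphenyl)-2-oxoethyl]-1H-pyrrole-2-carboxylate
Product: 17 4-(4-isopropoxyphenyl)-3-(4-methoxyphenyl)-1-[2-(4-methoxyphenyl)-2-oxoethyl]-1H-pyrrole-2-carboxylic acid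
Conditions: KOH, EtOH–THF–H2O, 70 °C; then aq. HCl
Reagents that add atoms: potassium hydroxide, [K+].[OH-]
Why: Saponification (ester hydrolysis by acyl–oxygen cleavage) of the electron-rich pyrrole ester needs heat but leaves the ketone and the aryl ethers intact.

Step 10
Reactants: 17 4-(4-isopropoxyphenyl)-3-(4-methoxyphenyl)-1-[2-(4-methoxyphenyl)-2-oxoethyl]-1H-pyrrole-2-carboxylic acid
Product: 19 7-(4-isopropoxyphenyl)-3,8-bis(4-methoxyphenyl)-1H-pyrrolo[2,1-c][1,4]oxazin-1-one, via mixed anhydride 18 (not isolated)
Conditions: Ac2O, NaOAc, 110 °C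
Reagents that add atoms: acetic anhydride, CC(=O)OC(C)=O (its acetyl group is held by 18 only)
Why: Cyclodehydration of the keto acid: mixed anhydride 18 acylates the enol oxygen of the neighbouring ketone in a 6-exo-trig closure, giving the enol lactone with ring A on C3, a well-established way to this pyrrolo-oxazinone core.

Step 11
Reactants: 19 7-(4-isopropoxyphenyl)-3,8-bis(4-methoxyphenyl)-1H-pyrrolo[2,1-c][1,4]oxazin-1-one
Product: 20 7-(4-hydroxyphenyl)-3,8-bis(4-methoxyphenyl)-1H-pyrrolo[2,1-c][1,4]oxazin-1-one
Conditions: BCl3, CH2Cl2, −78 → 0 °C; then H2O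
Reagents that add atoms: none
Why: Lewis-acid ether cleavage: BCl3 removes the isopropyl group, which ionises far more easily than methyl, so that only the ring B phenol is released while the two methyl ethers and the lactone survive at low temperature.

Step 12
Reactants: 20 7-(4-hydroxyphenyl)-3,8-bis(4-methoxyphenyl)-1H-pyrrolo[2,1-c][1,4]oxazin-1-one
Product: 21 7-(4-hydroxy-3-iodophenyl)-3,8-bis(4-methoxyphenyl)-1H-pyrrolo[2,1-c][1,4]oxazin-1-one
Conditions: NIS (1.0 equiv), TsOH·H2O (cat.), MeCN, 0 °C, dark
Reagents that add atoms: N-iodosuccinimide, O=C1CCC(=O)N1I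
Why: Electrophilic aromatic iodination: the free phenol ring B is the most activated arene, its para position is blocked and the first iodine deactivates it, so one equivalent of NIS should give the ortho mono-iodide while the acyl-deactivated pyrrole C6–H and the anisyl rings A and C react more slowly.

Step 13
Reactants: 21 7-(4-hydroxy-3-iodophenyl)-3,8-bis(4-methoxyphenyl)-1H-pyrrolo[2,1-c][1,4]oxazin-1-one
Product: 22 lukianol B, 7-(4-hydroxy-3-iodophenyl)-3,8-bis(4-hydroxyphenyl)-1H-pyrrolo[2,1-c][1,4]oxazin-1-one
Conditions: BBr3, CH2Cl2, −78 °C → rt; then H2O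
Reagents that add atoms: none
Why: Demethylation of the two aryl methyl ethers with BBr3 (Lewis-acid ether cleavage) is compatible with the aryl iodide and with the enol lactone, which tolerates the reagent at or below room temperature.

Compound list
1 | O-methyl-L-tyrosine methyl ester hydrochloride | Cl.COC(=O)[C@@H](N)Cc1ccc(OC)cc1 | starting material
2 | methyl (S)-3-(4-methoxyphenyl)-2-(2,2,2-trifluoroacetamido)propanoate | COC(=O)[C@H](Cc1ccc(OC)cc1)NC(=O)C(F)(F)F | intermediate
3 | methyl (S)-2-(N-chloro-2,2,2-trifluoroacetamido)-3-(4-methoxyphenyl)propanoate | COC(=O)[C@H](Cc1ccc(OC)cc1)N(Cl)C(=O)C(F)(F)F | intermediate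
4 | methyl 3-(4-methoxyphenyl)-2-[(2,2,2-trifluoroacetyl)imino]propanoate | COC(=O)C(Cc1ccc(OC)cc1)=NC(=O)C(F)(F)F | intermediate
5 | methyl (Z)-3-(4-methoxyphenyl)-2-(2,2,2-trifluoroacetamido)acrylate | COC(=O)/C(NC(=O)C(F)(F)F)=C/c1ccc(OC)cc1 | intermediate
6 | methyl 3-bromo-3-(4-methoxyphenyl)-2-[(2,2,2-trifluoroacetyl)imino]propanoate (racemic) | COC(=O)C(=NC(=O)C(F)(F)F)C(Br)c1ccc(OC)cc1 | intermediate
7 | methyl (Z)-3-bromo-3-(4-methoxyphenyl)-2-(2,2,2-trifluoroacetamido)acrylate | COC(=O)/C(NC(=O)C(F)(F)F)=C(/Br)c1ccc(OC)cc1 | intermediate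
8 | trimethylsilylacetylene | C#C[Si](C)(C)C | starting material
9 | methyl (Z)-3-(4-methoxyphenyl)-2-(2,2,2-trifluoroacetamido)-5-(trimethylsilyl)pent-2-en-4-ynoate | COC(=O)/C(NC(=O)C(F)(F)F)=C(/C#C[Si](C)(C)C)c1ccc(OC)cc1 | intermediate
10 | 4-iodophenol | Oc1ccc(I)cc1 | starting material
11 | 1-iodo-4-isopropoxybenzene | CC(C)Oc1ccc(I)cc1 | intermediate
12 | methyl 4-(4-isopropoxyphenyl)-3-(4-methoxyphenyl)-1-(2,2,2-trifluoroacetyl)-5-(trimethylsilyl)-1H-pyrrole-2-carboxylate | COC(=O)c1n(C(=O)C(F)(F)F)c([Si](C)(C)C)c(-c2ccc(OC(C)C)cc2)c1-c1ccc(OC)cc1 | intermediate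
13 | methyl 4-(4-isopropoxyphenyl)-3-(4-methoxyphenyl)-5-(trimethylsilyl)-1H-pyrrole-2-carboxylate | COC(=O)c1[nH]c([Si](C)(C)C)c(-c2ccc(OC(C)C)cc2)c1-c1ccc(OC)cc1 | intermediate
14 | methyl 4-(4-isopropoxyphenyl)-3-(4-methoxyphenyl)-1H-pyrrole-2-carboxylate | COC(=O)c1[nH]cc(-c2ccc(OC(C)C)cc2)c1-c1ccc(OC)cc1 | intermediate
15 | 2-bromo-4'-methoxyacetophenone | COc1ccc(cc1)C(=O)CBr | starting material
16 | methyl 4-(4-isopropoxyphenyl)-3-(4-methoxyphenyl)-1-[2-(4-methoxyphenyl)-2-oxoethyl]-1H-pyrrole-2-carboxylate | COC(=O)c1n(CC(=O)c2ccc(OC)cc2)cc(-c2ccc(OC(C)C)cc2)c1-c1ccc(OC)cc1 | intermediate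
17 | 4-(4-isopropoxyphenyl)-3-(4-methoxyphenyl)-1-[2-(4-methoxyphenyl)-2-oxoethyl]-1H-pyrrole-2-carboxylic acid | OC(=O)c1n(CC(=O)c2ccc(OC)cc2)cc(-c2ccc(OC(C)C)cc2)c1-c1ccc(OC)cc1 | intermediate
18 | acetic 4-(4-isopropoxyphenyl)-3-(4-methoxyphenyl)-1-[2-(4-methoxyphenyl)-2-oxoethyl]-1H-pyrrole-2-carboxylic anhydride | CC(=O)OC(=O)c1n(CC(=O)c2ccc(OC)cc2)cc(-c2ccc(OC(C)C)cc2)c1-c1ccc(OC)cc1 | intermediate
19 | 7-(4-isopropoxyphenyl)-3,8-bis(4-methoxyphenyl)-1H-pyrrolo[2,1-c][1,4]oxazin-1-one | O=c1oc(-c2ccc(OC)cc2)cn2cc(-c3ccc(OC(C)C)cc3)c(-c3ccc(OC)cc3)c12 | intermediate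
20 | 7-(4-hydroxyphenyl)-3,8-bis(4-methoxyphenyl)-1H-pyrrolo[2,1-c][1,4]oxazin-1-one | O=c1oc(-c2ccc(OC)cc2)cn2cc(-c3ccc(O)cc3)c(-c3ccc(OC)cc3)c12 | intermediate
21 | 7-(4-hydroxy-3-iodophenyl)-3,8-bis(4-methoxyphenyl)-1H-pyrrolo[2,1-c][1,4]oxazin-1-one | O=c1oc(-c2ccc(OC)cc2)cn2cc(-c3ccc(O)c(I)c3)c(-c3ccc(OC)cc3)c12 | intermediate
22 | lukianol B, 7-(4-hydroxy-3-iodophenyl)-3,8-bis(4-hydroxyphenyl)-1H-pyrrolo[2,1-c][1,4]oxazin-1-one | O=c1oc(-c2ccc(O)cc2)cn2cc(-c3ccc(O)c(I)c3)c(-c3ccc(O)cc3)c12 | target

Total step count: 13 (12 in the main line and 1 for the ring B iodide 11).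
Longest linear sequence: 12 steps (1 to 22 through steps 1–4 and 6–13).

Steps most likely to fail

1. Step 6, arylative cyclisation. What may go wrong: protonolysis of the vinylpalladium intermediate or metal-free ring closure may outrun aryl transfer, so that the ring closes without ring B, or oxidative addition of the electron-rich iodide may be slow. The fallback sets out from 9 and comes back at 13, and it separates ring closure from arylation. Iodine with K2CO3 in MeCN at 0 °C → rt should effect the same N5–C6 closure by 5-endo-dig iodoamination, with the iodonium-activated alkyne taking the place of the arylpalladium complex, to give methyl 4-iodo-3-(4-methoxyphenyl)-1-(2,2,2-trifluoroacetyl)-5-(trimethylsilyl)-1H-pyrrole-2-carboxylate F1. Its labile N-acyl group is removed by the aqueous carbonate work-up to leave methyl 4-iodo-3-(4-methoxyphenyl)-5-(trimethylsilyl)-1H-pyrrole-2-carboxylate F2, in which the halogen sits on C7 by the mechanism of the closure. Suzuki–Miyaura coupling of F2 with purchased 4-isopropoxyphenylboronic acid (Pd(OAc)2, SPhos, K3PO4, toluene–H2O, 80 °C) then places ring B on C7 and returns 13.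

2. Step 3, β-bromination. What may go wrong: loss of geometric control in the imine–enamine tautomerisation, so that bromine ends up trans to nitrogen and the later alkyne could not reach N5. The fallback sets out from 5 and comes back at 7, and it corrects the geometry after the step instead of within it. The bromination is run as before, and the unwanted isomer, methyl (E)-3-bromo-3-(4-methoxyphenyl)-2-(2,2,2-trifluoroacetamido)acrylate F3, is separated by chromatography. F3 is then subjected to E/Z photoisomerisation (hν above 300 nm, MeCN), a standard operation for dehydroamino esters, to a photostationary mixture from which 7 is again removed; the cycle is repeated until F3 is used up.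

3. Step 12, mono-iodination. What may go wrong: competing iodination at the pyrrole C6–H or on an anisyl ring, or a second iodination of ring B. The fallback sets out from 20 and comes back at 21, and it moves the control from the reagent to the substrate by iodinating the phenoxide in place of the neutral phenol. Compound 20 is treated with one equivalent of benzyltrimethylammonium dichloroiodate and NaHCO3 in CH2Cl2–MeOH at 0 °C; under these conditions a phenoxide should react many orders of magnitude faster than an acylpyrrole or an aryl ether, and the dosing to one equivalent holds the reaction at the mono-iodide. This fallback forms no compound outside the list: none F0.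

Further compounds
F1 | step 6 | methyl 4-iodo-3-(4-methoxyphenyl)-1-(2,2,2-trifluoroacetyl)-5-(trimethylsilyl)-1H-pyrrole-2-carboxylate | COC(=O)c1n(C(=O)C(F)(F)F)c([Si](C)(C)C)c(I)c1-c1ccc(OC)cc1
F2 | step 6 | methyl 4-iodo-3-(4-methoxyphenyl)-5-(trimethylsilyl)-1H-pyrrole-2-carboxylate | COC(=O)c1[nH]c([Si](C)(C)C)c(I)c1-c1ccc(OC)cc1
F3 | step 3 | methyl (E)-3-bromo-3-(4-methoxyphenyl)-2-(2,2,2-trifluoroacetamido)acrylate | COC(=O)/C(NC(=O)C(F)(F)F)=C(\Br)c1ccc(OC)cc1
F0 | step 12 | none | none
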